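Remark on the chemistry (C2 stereochemistry): a dirhodium carboxylate carbenoid inserting into a benzyl ether C–H bond is expected to turn the aryl away from the ligand sphere, which puts it on the concave face, cis to the lactone carbonyl; the insertion product is therefore formulated as that epimer (17, R at the syringyl carbon), not as the convex-face isomer that would map directly onto the target, and C2 is corrected afterwards by acid equilibration of the monocyclic ether (step 14).
Remark on the starting materials: methyl 4-chloro-4-oxobutanoate, a commercial half-ester chloride of succinic acid, is used in place of succinic anhydride and saves one step.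

## Structural features

The target is a 2,3,4-trisubstituted tetrahydrofuran (O1, C2 to C5): C2 carries the 4-hydroxy-3,5-dimethoxyphenyl (syringyl) ring, C3 a CH2O arm (C9) acylated by (E)-ferulic acid, C4 a 4-hydroxy-3-methoxybenzyl (guaiacylmethyl, benzylic carbon C7') group, and C5 is an unsubstituted OCH2. The three stereocentres are contiguous, (2S,3R,4R), with the C2 aryl trans to the C3 arm and the C3 and C4 arms cis to each other. Fragile elements are the three free phenols (oxidation, quinone methide formation), the conjugated ferulate ester (base, nucleophiles, hydrogenation) and the C2–O1 bond, a benzylic ether of an electron-rich arene that acid can ionise and palladium can hydrogenolyse. The real difficulty is the cis relation between C3 and C4: it is the less stable arrangement and sits on two centres that cannot be equilibrated, whereas C2 can be, through its benzylic cation. The key step uses the fact that C2–H is both benzylic and alpha to O1 and lies five atoms from C3, so a carbenoid at C3 can insert into it and close the ring. That carbenoid is held in a butyrolactone joining the C9 carbonyl to C7'; the lactone forces C9 and C7' cis, which is exactly the C3/C4 relation required, and its benzylic C7'–O bond is removed later by hydrogenolysis. The ferulate and the free phenols are therefore introduced only after that hydrogenolysis.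

## Logic of the disconnections

25 to 24: the three phenolic O–H bonds are traced back to O–Si bonds. Free phenols would compete in acylation and open quinone methide pathways, and one kind of silyl ether on all three rings can be removed in a single operation. The gain is a single protecting-group regime. The demand is a last step mild enough to spare the cinnamate ester and the C2–O1 bond.

24 to 20 and 23: the acyl–oxygen bond of the C9 ester is cut. It is the only bond joining two halves of very different complexity, and the enoate could not pass through hydrogenolysis or borane. The gain is convergence, and 23 comes in one operation from 21 (through 22). The demand is a neutral acylation of a primary alcohol beside two stereocentres, with no free phenol on 23.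

20 to 19: the C2–O1 bond is cut and remade on the other face of C2. The insertion is expected to deliver the C2 epimer, and C2 is the only centre with an ionisable bond. The gain is that the stereochemical problem at C2 is separated from the C–C bond formation, and both C2 epimers converge. The demand is an equilibrium that favours the 2,3-trans ring and a cation that recloses on oxygen faster than it alkylates the guaiacyl ring.

19 to 18 to 17: C9 is raised from alcohol to acid, and the C7'–H bond is replaced by a C7'–O bond to that carboxyl. The resulting lactone ties C3 and C4 cis and supplies the carbonyl that stabilises a diazo group at C3. The gain is a rigid bicycle in which the C3/C4 relation is enforced by ring fusion. The demand is a hydrogenolysis that cleaves the benzylic acyloxy bond and spares the benzylic ether, and a reduction that touches only the acid.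

17 to 16: the C2–C3 bond is cut. C2–H is the most hydridic C–H bond within reach of C3, so the ring opens to a monocyclic lactone with only one stereocentre that matters (C4). The gain is one ring, one skeletal bond and two stereocentres. The demand is a carbenoid that inserts 1,5 in preference to hydride shift, dimerisation or attack on the arenes.

16 to 14: the C3=N2 bond is removed. The gain is a plain lactone. The demand is diazo transfer to a carbon that is not acidic enough for direct transfer, which calls for temporary activation as the trifluoroacetyl compound 15.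

14 to 9 and 13: the O1–C2 ether bond is cut. This separates the syringyl unit as an electrophile; 13 comes from 10 through 11 and 12. The gain is convergence. The demand is an etherification without base, because the alkoxide of 9 would translactonise.

9 to 8 to 7: the C5 carbon is traced back from alcohol to acid to acyl oxazolidinone. The gain is that C4 becomes the alpha carbon of an imide. The demand is auxiliary cleavage and acid reduction that leave the lactone and the aryl silyl ether intact.

7 to 5 and 2 (through 6): the C4–C7' bond and the lactone C–O bond are cut. An aldol at this bond sets the absolute configuration of C4 from the auxiliary, and the aldol hydroxyl becomes the lactone oxygen. The gain is two simple achiral carbon fragments. The demand is a syn-selective boron aldol with an electron-rich aldehyde.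

5 to 3 and 4, and 2 to 1: the N–acyl bond and the O–Si bond are cut, leaving commercial materials.

## Other disconnections considered

Alternative 1: the C4–C7' and C2–C3 bonds are cut together, with no ring closed.
- Forward step: the magnesium alkoxide of the mono-silylated butynediol A1 directs anti addition of the benzylic Grignard reagent A2 across the alkyne; ZnCl2 turns the alkenylmagnesium into an alkenylzinc, which adds to aldehyde 11 under a chiral amino alcohol to give the ene-diol A3.
- In its favour: two skeletal bonds and the whole carbon frame of the ring in one flask from three simple pieces. On step economy this is better than the chosen plan.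
- Against it here: C3 and C4 are still sp2 in A3. They must be set later by hydrogenating a tetrasubstituted alkene in the derived dihydrofuran, where only C2 controls the face; syn addition anti to the aryl gives the all-cis ring.
- Consequence: C2 has to start in the opposite spatial sense, which is how A3 is formulated (its S descriptor comes from a changed priority order, not from the arrangement of the target), and must be equilibrated by acid at the end. On this endgame correction the two plans are equal.
- Further weaknesses: benzylic Grignard reagents homocouple easily; ligand-controlled addition of a fully substituted alkenylzinc to a hindered, electron-rich aldehyde is the least secure element; hydrogenation beside a benzylic ether risks hydrogenolysis.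
- Comparison: the chosen plan takes its absolute control from an auxiliary aldol and its C3/C4 relation from ring fusion, which is mechanistically safer but longer.

Alternative 2: the C4–C5 bond and the C7'–O lactone bond are cut.
- Forward step: Me3SiOTf opens the dioxanone A4 to an oxocarbenium ion on O1, which attacks the styrene at C4; the carboxylate on C3 then captures the benzylic cation at C7' to give the furofuranone A5.
- In its favour: two rings close in one step against one in the chosen plan, which is better. A5 is the convex-face C2 epimer of 17 in other protecting groups, because C2 arrives preset from a beta-hydroxy acid and the tosylate keeps it from ionising. On C2 control this is superior, since no epimerisation step is needed; the endgame is otherwise the same, which is equal.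
- Against it here: A4 must be made as one enantiomer with the syringyl and styryl groups cis, which needs a syn-selective aldol of a beta,gamma-unsaturated acid derivative that can slip into conjugation. The electron-rich styrene may oligomerise under the Lewis acid.
- Protecting groups: two different phenol groups are carried. The benzyl ether falls in the lactone hydrogenolysis and leaves a free guaiacyl phenol before the esterification, and the tosylate needs nucleophilic or reductive removal that the ferulate would not tolerate.
- Comparison: step count is similar to the chosen plan; the cationic cascade is more ambitious, and the carbenoid insertion has fewer competing ionic pathways.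

Alternative 3: the C3–C4 bond is cut.
- Forward step: Cp2TiCl (trivalent titanium, from Cp2TiCl2 and Zn) opens the terminal epoxide of A6 to a radical at C3, which adds 5-exo to the cinnamyl alkene; the benzylic radical is reduced by a second equivalent and protonated to give A7.
- In its favour: A7 is 20 with tert-butyldimethylsilyl in place of triisopropylsilyl groups, so the ring, C3, C4 and the free C9 hydroxyl arrive in one step with no sacrificial lactone, no hydrogenolysis and no redox adjustment. This is clearly better on step economy, and the neutral conditions suit silyl ethers as well as those of the chosen plan, which is equal.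
- Against it here: C3 and C4 are set together under substrate control by the C2 aryl through a chair-like transition state of a planar radical. Neither centre can be equilibrated afterwards, so any other isomer is lost.
- Precursor: A6 needs an enantioselective synthesis of an aryl epoxy carbinol and etherification of a hindered benzylic alcohol beside an epoxide, where a Payne rearrangement threatens under base. Titanium is stoichiometric.
- Comparison: the chosen plan fixes C4 by an auxiliary, C3 by ring fusion and C2 by thermodynamics, so it is longer but more secure in its stereochemistry.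

Key step: step 11

## Route

Step 1
Reactants: 1 vanillin
Product: 2 3-methoxy-4-(triisopropylsilyloxy)benzaldehyde
Conditions: TIPSCl, imidazole, DMF, rt
Reagents that add atoms: triisopropylsilyl chloride, CC(C)[Si](Cl)(C(C)C)C(C)C
Why: Imidazole-promoted silylation of a phenol; the bulky aryl silyl ether should survive boron enolates, peroxide, borane, hydrogenolysis and mild acid and fall only to fluoride at the end.

Step 2
Reactants: 3 (S)-4-benzyl-1,3-oxazolidin-2-one; 4 methyl 4-chloro-4-oxobutanoate
Product: 5 methyl 4-[(4S)-4-benzyl-2-oxo-1,3-oxazolidin-3-yl]-4-oxobutanoate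
Conditions: n-BuLi, THF, −78 °C; then 4, −78 → 0 °C
Reagents that add atoms: none
Why: N-acylation of the lithiated oxazolidinone by an acid chloride (installation of the Evans auxiliary); the methyl ester is far less electrophilic than the acid chloride and stays intact.

Step 3
Reactants: 5 methyl 4-[(4S)-4-benzyl-2-oxo-1,3-oxazolidin-3-yl]-4-oxobutanoate; 2 3-methoxy-4-(triisopropylsilyloxy)benzaldehyde
Product: 7 (4S)-4-benzyl-3-{[(2S,3S)-2-[3-methoxy-4-(triisopropylsilyloxy)phenyl]-5-oxooxolan-3-yl]carbonyl}-1,3-oxazolidin-2-one, via syn-aldol hydroxy ester 6 (not isolated)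
Conditions: Bu2BOTf, iPr2NEt, CH2Cl2, −78 → 0 °C; 2, −78 → 0 °C; pH 7 buffer, MeOH, H2O2, 0 °C; then PPTS (cat.), PhMe, 50 °C
Reagents that add atoms: none
Why: Evans syn-aldol through the Z-boron enolate and a Zimmerman–Traxler chair; the benzyl group of the auxiliary shields one enolate face, so the alpha carbon (the future C4) should form S and the carbinol S, and the gamma-hydroxy ester then lactonises by acid-catalysed transesterification to the trans lactone. The carbinol centre is sacrificial, so only the alpha centre has to be right.

Step 4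
Reactants: 7 (4S)-4-benzyl-3-{[(2S,3S)-2-[3-methoxy-4-(triisopropylsilyloxy)phenyl]-5-oxooxolan-3-yl]carbonyl}-1,3-oxazolidin-2-one
Product: 8 (2S,3S)-2-[3-methoxy-4-(triisopropylsilyloxy)phenyl]-5-oxooxolane-3-carboxylic acid
Conditions: LiOH, H2O2, THF/H2O, 0 °C; Na2SO3; 1 M HCl to pH 3
Reagents that add atoms: hydrogen peroxide, OO
Why: Auxiliary removal with LiOOH, which attacks the exocyclic imide carbonyl selectively; sulfite reduces the peracid and acidification recloses any lactone opened by hydroxide. The alpha centre is not epimerisable as its carboxylate.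

Step 5
Reactants: 8 (2S,3S)-2-[3-methoxy-4-(triisopropylsilyloxy)phenyl]-5-oxooxolane-3-carboxylic acid
Product: 9 (4R,5S)-4-(hydroxymethyl)-5-[3-methoxy-4-(triisopropylsilyloxy)phenyl]oxolan-2-one
Conditions: BH3·SMe2, THF, 0 °C → rt; MeOH
Reagents that add atoms: none
Why: Chemoselective borane reduction; the acid forms an acyloxyborane that is reduced much faster than the lactone, and the non-basic conditions avoid translactonisation onto the new primary alcohol.

Step 6
Reactants: 10 syringaldehyde
Product: 11 3,5-dimethoxy-4-(triisopropylsilyloxy)benzaldehyde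
Conditions: TIPSCl, imidazole, DMF, 40 °C
Reagents that add atoms: triisopropylsilyl chloride, CC(C)[Si](Cl)(C(C)C)C(C)C
Why: Silylation of the flanked but acidic phenol (para to the aldehyde); gentle warming compensates for the two ortho methoxy groups.

Step 7
Reactants: 11 3,5-dimethoxy-4-(triisopropylsilyloxy)benzaldehyde
Product: 12 [3,5-dimethoxy-4-(triisopropylsilyloxy)phenyl]methanol
Conditions: NaBH4, MeOH/THF, 0 °C
Reagents that add atoms: none
Why: Borohydride reduction of an aromatic aldehyde; the aryl silyl ether tolerates the short, cold exposure to methoxide.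

Step 8
Reactants: 12 [3,5-dimethoxy-4-(triisopropylsilyloxy)phenyl]methanol
Product: 13 3,5-dimethoxy-4-(triisopropylsilyloxy)benzyl 2,2,2-trichloroacetimidate
Conditions: Cl3CCN, DBU (cat.), CH2Cl2, 0 °C; used at once
Reagents that add atoms: trichloroacetonitrile, N#CC(Cl)(Cl)Cl
Why: Base-catalysed addition of the alcohol to trichloroacetonitrile (imidate formation); the product is used without storage because the electron-rich benzyl imidate ionises easily.

Step 9
Reactants: 9 (4R,5S)-4-(hydroxymethyl)-5-[3-methoxy-4-(triisopropylsilyloxy)phenyl]oxolan-2-one; 13 3,5-dimethoxy-4-(triisopropylsilyloxy)benzyl 2,2,2-trichloroacetimidate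
Product: 14 (4R,5S)-4-({[3,5-dimethoxy-4-(triisopropylsilyloxy)benzyl]oxy}methyl)-5-[3-methoxy-4-(triisopropylsilyloxy)phenyl]oxolan-2-one
Conditions: CSA (10 mol %), CH2Cl2, 0 °C → rt
Reagents that add atoms: none
Why: Acid-catalysed benzylation with a trichloroacetimidate; protonation releases trichloroacetamide and a stabilised syringylmethyl cation that the primary alcohol captures, and in the absence of base the lactone cannot translactonise.

Step 10
Reactants: 14 (4R,5S)-4-({[3,5-dimethoxy-4-(triisopropylsilyloxy)benzyl]oxy}methyl)-5-[3-methoxy-4-(triisopropylsilyloxy)phenyl]oxolan-2-one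
Product: 16 (4R,5S)-3-diazo-4-({[3,5-dimethoxy-4-(triisopropylsilyloxy)benzyl]oxy}methyl)-5-[3-methoxy-4-(triisopropylsilyloxy)phenyl]oxolan-2-one, via trifluoroacetyl lactone 15 (not isolated)
Conditions: LiN(SiMe3)2, THF, −78 °C; CF3CO2CH2CF3, −78 °C; 5% HCl work-up; then p-ABSA, Et3N, H2O (1 equiv), MeCN, rt
Reagents that add atoms: 4-acetamidobenzenesulfonyl azide, CC(=O)Nc1ccc(cc1)S(=O)(=O)N=[N+]=[N-]; 2,2,2-trifluoroethyl trifluoroacetate, O=C(OCC(F)(F)F)C(F)(F)F (its CF3CO group stays only in 15)
Why: Detrifluoroacetylative diazo transfer; the lactone enolate is C-acylated and the activated 1,3-dicarbonyl compound takes the diazo group from the sulfonyl azide while the trifluoroacetyl group leaves as the N-acyl sulfonamide. C4 carries no acidic hydrogen and no beta leaving group, so its configuration is untouched.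

Step 11
Reactants: 16 (4R,5S)-3-diazo-4-({[3,5-dimethoxy-4-(triisopropylsilyloxy)benzyl]oxy}methyl)-5-[3-methoxy-4-(triisopropylsilyloxy)phenyl]oxolan-2-one
Product: 17 (3S,3aR,6R,6aS)-6-[3,5-dimethoxy-4-(triisopropylsilyloxy)phenyl]-3-[3-methoxy-4-(triisopropylsilyloxy)phenyl]tetrahydro-1H,3H-furo[3,4-c]furan-1-one
Conditions: Rh2(OAc)4 (2 mol %), CH2Cl2, rt, slow addition of 16
Reagents that add atoms: none
Why: Rh2(OAc)4 decomposes the diazo lactone with loss of N2 to an electrophilic carbenoid on divalent rhodium at C3, flanked by the lactone carbonyl. The carbenoid reaches the syringylmethyl C–H bond five atoms away, which is hydridic because it is benzylic to an electron-rich arene and alpha to the ether oxygen, and inserts through a three-centre transition state with hydride-transfer character (closest known reaction type: intramolecular 1,5 C–H insertion of alpha-diazo butyrolactones into benzyl ethers under dirhodium carboxylate catalysis). The tetrahydrofuran closes as a five-membered ring by formation of the C2–C3 bond; other ring sizes would need unactivated C–H bonds, and an oxonium ylide at O1 would be a strained four-membered ring. C3 is controlled by the ring fusion: the dioxabicyclo[3.3.0]octanone can only be cis-fused, so the C3 carbonyl carbon ends cis to C7' on C4, and C4 itself comes unchanged from the auxiliary aldol. C2 is controlled by the transition state: the aryl is expected to turn away from the carboxylate ligands around rhodium and so to lie on the concave face, cis to the lactone carbonyl (R at C2), which is the opposite of what the target needs. This is accepted because C2 alone among the three centres can be equilibrated later (step 14), where both C2 epimers converge. The step therefore has to deliver only chemoselectivity (insertion over 1,2-hydride shift from C4–H and over carbene dimerisation, helped by slow addition and the activated C–H bond) and the cis fusion, and the substrate enforces both.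

Step 12
Reactants: 17 (3S,3aR,6R,6aS)-6-[3,5-dimethoxy-4-(triisopropylsilyloxy)phenyl]-3-[3-methoxy-4-(triisopropylsilyloxy)phenyl]tetrahydro-1H,3H-furo[3,4-c]furan-1-one
Product: 18 (2R,3S,4R)-2-[3,5-dimethoxy-4-(triisopropylsilyloxy)phenyl]-4-[3-methoxy-4-(triisopropylsilyloxy)benzyl]oxolane-3-carboxylic acid
Conditions: H2 (1 atm), 10% Pd/C, Et3N, EtOAc, rt; pH 4 citrate work-up
Reagents that add atoms: none
Why: Benzylic C–O hydrogenolysis of the aryl lactone (a cyclic benzyl ester) on palladium gives the acid and the guaiacyl CH2; benzyl esters cleave faster than benzyl ethers, the amine further suppresses ether cleavage, and the C2–O1 bond lies on the shielded concave face. No stereocentre is formed and the sacrificial C7' centre disappears.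

Step 13
Reactants: 18 (2R,3S,4R)-2-[3,5-dimethoxy-4-(triisopropylsilyloxy)phenyl]-4-[3-methoxy-4-(triisopropylsilyloxy)benzyl]oxolane-3-carboxylic acid
Product: 19 [(2R,3R,4R)-2-[3,5-dimethoxy-4-(triisopropylsilyloxy)phenyl]-4-[3-methoxy-4-(triisopropylsilyloxy)benzyl]oxolan-3-yl]methanol
Conditions: BH3·SMe2, THF, 0 °C → rt; MeOH
Reagents that add atoms: none
Why: Borane reduction of the carboxylic acid to the primary alcohol at C9; aryl silyl ethers and the benzylic ether are inert, and the descriptor at C3 changes only because the priorities change.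

Step 14
Reactants: 19 [(2R,3R,4R)-2-[3,5-dimethoxy-4-(triisopropylsilyloxy)phenyl]-4-[3-methoxy-4-(triisopropylsilyloxy)benzyl]oxolan-3-yl]methanol
Product: 20 [(2S,3R,4R)-2-[3,5-dimethoxy-4-(triisopropylsilyloxy)phenyl]-4-[3-methoxy-4-(triisopropylsilyloxy)benzyl]oxolan-3-yl]methanol
Conditions: BF3·OEt2 (0.3 equiv), CH2Cl2, −40 → 0 °C; Et3N quench
Reagents that add atoms: none
Why: Acid-catalysed epimerisation of a 2-aryltetrahydrofuran by reversible SN1 opening; BF3 on O1 ionises the C2–O1 bond to a p-silyloxybenzyl cation, and rotation about C2–C3 followed by 5-exo reclosure through the C5 oxygen should lead to the thermodynamic ring with the aryl trans to the C3 arm (S at C2). C3 and C4 have no ionisable bond and keep their configuration; low temperature and sub-stoichiometric acid are chosen so that Friedel–Crafts attack of the guaiacyl ring on the cation does not compete.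

Step 15
Reactants: 21 ferulic acid
Product: 23 (E)-3-[3-methoxy-4-(triisopropylsilyloxy)phenyl]prop-2-enoic acid, via bis-silylated ferulate 22 (not isolated)
Conditions: TIPSCl (2.2 equiv), imidazole, DMF, rt; then K2CO3, THF/MeOH/H2O, 0 °C; 1 M HCl to pH 3
Reagents that add atoms: triisopropylsilyl chloride, CC(C)[Si](Cl)(C(C)C)C(C)C
Why: Silylation of phenol and acid, then selective hydrolysis of the far more labile silyl ester by attack at silicon, which leaves the aryl silyl ether and the E-alkene untouched.

Step 16
Reactants: 20 [(2S,3R,4R)-2-[3,5-dimethoxy-4-(triisopropylsilyloxy)phenyl]-4-[3-methoxy-4-(triisopropylsilyloxy)benzyl]oxolan-3-yl]methanol; 23 (E)-3-[3-methoxy-4-(triisopropylsilyloxy)phenyl]prop-2-enoic acid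
Product: 24 [(2S,3R,4R)-2-[3,5-dimethoxy-4-(triisopropylsilyloxy)phenyl]-4-[3-methoxy-4-(triisopropylsilyloxy)benzyl]oxolan-3-yl]methyl (E)-3-[3-methoxy-4-(triisopropylsilyloxy)phenyl]prop-2-enoate
Conditions: EDC·HCl, DMAP (cat.), CH2Cl2, 0 °C → rt
Reagents that add atoms: none
Why: Steglich esterification of the primary alcohol; the neutral conditions leave C2 and the silyl ethers alone and no phenol is free to compete for the activated acid.

Step 17
Reactants: 24 [(2S,3R,4R)-2-[3,5-dimethoxy-4-(triisopropylsilyloxy)phenyl]-4-[3-methoxy-4-(triisopropylsilyloxy)benzyl]oxolan-3-yl]methyl (E)-3-[3-methoxy-4-(triisopropylsilyloxy)phenyl]prop-2-enoate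
Product: 25 [(2S,3R,4R)-2-(4-hydroxy-3,5-dimethoxyphenyl)-4-(4-hydroxy-3-methoxybenzyl)oxolan-3-yl]methyl (E)-3-(4-hydroxy-3-methoxyphenyl)prop-2-enoate (CNP0289934.1)
Conditions: TBAF (3.5 equiv), AcOH (3.5 equiv), THF, 0 °C
Reagents that add atoms: none
Why: Fluoride cleavage of the three aryl silyl ethers; acetic acid buffers the phenoxides so that the cinnamate ester is not transesterified and C2 is not opened through a quinone methide.

## Compound list

1 | vanillin | COc1cc(C=O)ccc1O | starting material
2 | 3-methoxy-4-(triisopropylsilyloxy)benzaldehyde | COc1cc(C=O)ccc1O[Si](C(C)C)(C(C)C)C(C)C | intermediate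
3 | (S)-4-benzyl-1,3-oxazolidin-2-one | O=C1N[C@@H](Cc2ccccc2)CO1 | starting material
4 | methyl 4-chloro-4-oxobutanoate | COC(=O)CCC(Cl)=O | starting material
5 | methyl 4-[(4S)-4-benzyl-2-oxo-1,3-oxazolidin-3-yl]-4-oxobutanoate | COC(=O)CCC(=O)N1[C@@H](Cc2ccccc2)COC1=O | intermediate
6 | methyl (3S,4S)-3-{[(4S)-4-benzyl-2-oxo-1,3-oxazolidin-3-yl]carbonyl}-4-hydroxy-4-[3-methoxy-4-(triisopropylsilyloxy)phenyl]butanoate | COC(=O)C[C@H](C(=O)N1[C@@H](Cc2ccccc2)COC1=O)[C@H](O)c1ccc(O[Si](C(C)C)(C(C)C)C(C)C)c(OC)c1 | intermediate (not isolated)
7 | (4S)-4-benzyl-3-{[(2S,3S)-2-[3-methoxy-4-(triisopropylsilyloxy)phenyl]-5-oxooxolan-3-yl]carbonyl}-1,3-oxazolidin-2-one | O=C1O[C@H](c2ccc(O[Si](C(C)C)(C(C)C)C(C)C)c(OC)c2)[C@@H](C(=O)N2[C@@H](Cc3ccccc3)COC2=O)C1 | intermediate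
8 | (2S,3S)-2-[3-methoxy-4-(triisopropylsilyloxy)phenyl]-5-oxooxolane-3-carboxylic acid | O=C1O[C@H](c2ccc(O[Si](C(C)C)(C(C)C)C(C)C)c(OC)c2)[C@@H](C(=O)O)C1 | intermediate
9 | (4R,5S)-4-(hydroxymethyl)-5-[3-methoxy-4-(triisopropylsilyloxy)phenyl]oxolan-2-one | O=C1O[C@H](c2ccc(O[Si](C(C)C)(C(C)C)C(C)C)c(OC)c2)[C@@H](CO)C1 | intermediate
10 | syringaldehyde | COc1cc(C=O)cc(OC)c1O | starting material
11 | 3,5-dimethoxy-4-(triisopropylsilyloxy)benzaldehyde | COc1cc(C=O)cc(OC)c1O[Si](C(C)C)(C(C)C)C(C)C | intermediate
12 | [3,5-dimethoxy-4-(triisopropylsilyloxy)phenyl]methanol | COc1cc(CO)cc(OC)c1O[Si](C(C)C)(C(C)C)C(C)C | intermediate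
13 | 3,5-dimethoxy-4-(triisopropylsilyloxy)benzyl 2,2,2-trichloroacetimidate | COc1cc(COC(=N)C(Cl)(Cl)Cl)cc(OC)c1O[Si](C(C)C)(C(C)C)C(C)C | intermediate
14 | (4R,5S)-4-({[3,5-dimethoxy-4-(triisopropylsilyloxy)benzyl]oxy}methyl)-5-[3-methoxy-4-(triisopropylsilyloxy)phenyl]oxolan-2-one | O=C1O[C@H](c2ccc(O[Si](C(C)C)(C(C)C)C(C)C)c(OC)c2)[C@@H](COCc2cc(OC)c(O[Si](C(C)C)(C(C)C)C(C)C)c(OC)c2)C1 | intermediate
15 | (4R,5S)-4-({[3,5-dimethoxy-4-(triisopropylsilyloxy)benzyl]oxy}methyl)-5-[3-methoxy-4-(triisopropylsilyloxy)phenyl]-3-(trifluoroacetyl)oxolan-2-one (C3 unassigned, enolisable) | O=C1O[C@H](c2ccc(O[Si](C(C)C)(C(C)C)C(C)C)c(OC)c2)[C@@H](COCc2cc(OC)c(O[Si](C(C)C)(C(C)C)C(C)C)c(OC)c2)C1C(=O)C(F)(F)F | intermediate (not isolated)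
16 | (4R,5S)-3-diazo-4-({[3,5-dimethoxy-4-(triisopropylsilyloxy)benzyl]oxy}methyl)-5-[3-methoxy-4-(triisopropylsilyloxy)phenyl]oxolan-2-one | O=C1O[C@H](c2ccc(O[Si](C(C)C)(C(C)C)C(C)C)c(OC)c2)[C@@H](COCc2cc(OC)c(O[Si](C(C)C)(C(C)C)C(C)C)c(OC)c2)C1=[N+]=[N-] | intermediate
17 | (3S,3aR,6R,6aS)-6-[3,5-dimethoxy-4-(triisopropylsilyloxy)phenyl]-3-[3-methoxy-4-(triisopropylsilyloxy)phenyl]tetrahydro-1H,3H-furo[3,4-c]furan-1-one | O=C1O[C@H](c2ccc(O[Si](C(C)C)(C(C)C)C(C)C)c(OC)c2)[C@H]2CO[C@@H](c3cc(OC)c(O[Si](C(C)C)(C(C)C)C(C)C)c(OC)c3)[C@@H]12 | intermediate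
18 | (2R,3S,4R)-2-[3,5-dimethoxy-4-(triisopropylsilyloxy)phenyl]-4-[3-methoxy-4-(triisopropylsilyloxy)benzyl]oxolane-3-carboxylic acid | OC(=O)[C@H]1[C@@H](Cc2ccc(O[Si](C(C)C)(C(C)C)C(C)C)c(OC)c2)CO[C@H]1c1cc(OC)c(O[Si](C(C)C)(C(C)C)C(C)C)c(OC)c1 | intermediate
19 | [(2R,3R,4R)-2-[3,5-dimethoxy-4-(triisopropylsilyloxy)phenyl]-4-[3-methoxy-4-(triisopropylsilyloxy)benzyl]oxolan-3-yl]methanol | OC[C@H]1[C@@H](Cc2ccc(O[Si](C(C)C)(C(C)C)C(C)C)c(OC)c2)CO[C@H]1c1cc(OC)c(O[Si](C(C)C)(C(C)C)C(C)C)c(OC)c1 | intermediate
20 | [(2S,3R,4R)-2-[3,5-dimethoxy-4-(triisopropylsilyloxy)phenyl]-4-[3-methoxy-4-(triisopropylsilyloxy)benzyl]oxolan-3-yl]methanol | OC[C@H]1[C@@H](Cc2ccc(O[Si](C(C)C)(C(C)C)C(C)C)c(OC)c2)CO[C@@H]1c1cc(OC)c(O[Si](C(C)C)(C(C)C)C(C)C)c(OC)c1 | intermediate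
21 | ferulic acid | COc1cc(/C=C/C(=O)O)ccc1O | starting material
22 | triisopropylsilyl (E)-3-[3-methoxy-4-(triisopropylsilyloxy)phenyl]prop-2-enoate | COc1cc(/C=C/C(=O)O[Si](C(C)C)(C(C)C)C(C)C)ccc1O[Si](C(C)C)(C(C)C)C(C)C | intermediate (not isolated)
23 | (E)-3-[3-methoxy-4-(triisopropylsilyloxy)phenyl]prop-2-enoic acid | COc1cc(/C=C/C(=O)O)ccc1O[Si](C(C)C)(C(C)C)C(C)C | intermediate
24 | [(2S,3R,4R)-2-[3,5-dimethoxy-4-(triisopropylsilyloxy)phenyl]-4-[3-methoxy-4-(triisopropylsilyloxy)benzyl]oxolan-3-yl]methyl (E)-3-[3-methoxy-4-(triisopropylsilyloxy)phenyl]prop-2-enoate | COc1cc(/C=C/C(=O)OC[C@H]2[C@@H](Cc3ccc(O[Si](C(C)C)(C(C)C)C(C)C)c(OC)c3)CO[C@@H]2c2cc(OC)c(O[Si](C(C)C)(C(C)C)C(C)C)c(OC)c2)ccc1O[Si](C(C)C)(C(C)C)C(C)C | intermediate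
25 | [(2S,3R,4R)-2-(4-hydroxy-3,5-dimethoxyphenyl)-4-(4-hydroxy-3-methoxybenzyl)oxolan-3-yl]methyl (E)-3-(4-hydroxy-3-methoxyphenyl)prop-2-enoate | COc1cc(/C=C/C(=O)OC[C@H]2[C@@H](Cc3ccc(O)c(OC)c3)CO[C@@H]2c2cc(OC)c(O)c(OC)c2)ccc1O | target

## Step count and least certain steps

Total step count: 17. Longest linear sequence: 12 steps (steps 1, 3, 4, 5, 9, 10, 11, 12, 13, 14, 16, 17).

Step 11 (key step). The carbenoid may be diverted before it reaches the benzylic C–H bond: 1,2-hydride shift from C4–H to a butenolide, dimerisation at higher concentration, or addition to one of the electron-rich arenes. Facial selectivity at C2 is not a risk, since any convex-face epimer is carried along and converges in step 14. The fallback forms the C2–C3 bond by an enolate aldol; it sets out from 9 and returns at 20.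
- Hydrogenolysis of 9 over Pd/C (no benzylic ether is present yet), then acid-catalysed relactonisation, should give (4R)-4-[3-methoxy-4-(triisopropylsilyloxy)benzyl]oxolan-2-one F1.
- Its lithium enolate (LiN(SiMe3)2, THF, −78 °C) should add to 11 trans to the benzyl group to give the aldol lactone F2.
- LiAlH4 should reduce F2 to the triol F3.
- BF3·OEt2 should ionise the benzylic alcohol of F3 and close the ring through the C5 oxygen to the 2,3-trans ether 20.

Step 12. Over-reduction is the danger: the C2–O1 bond is also benzylic to a p-silyloxyaryl ring and could be hydrogenolysed, opening the tetrahydrofuran, or the amine may slow lactone cleavage until the ether competes. The fallback removes the C7' oxygen by a radical deoxygenation that cannot touch the ether; it sets out from 17 and returns at 19.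
- LiBH4 should reduce the lactone of 17 to the diol F4.
- PivCl and pyridine at −20 °C should acylate only the primary hydroxyl, giving the pivalate F5.
- PhOC(S)Cl, pyridine and DMAP should convert the benzylic alcohol into the thionocarbonate F6.
- Bu3SnH and AIBN in toluene at 80 °C (Barton–McCombie) should give the deoxygenated pivalate F7.
- iBu2AlH at −78 °C should release 19.

Step 14. The benzylic cation may alkylate the guaiacyl ring (irreversible Friedel–Crafts closure to an aryltetralin) in place of reclosing on oxygen, or equilibration may stop short and leave the all-cis ring. The fallback moves the epimerisation to an anionic pathway with no electrophilic arene chemistry; it sets out from 19 and returns at 25.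
- TBAF and AcOH should desilylate 19 to the all-cis triol 4-[(2R,3R,4R)-4-(4-hydroxy-3-methoxybenzyl)-3-(hydroxymethyl)oxolan-2-yl]-2,6-dimethoxyphenol F8.
- Warming F8 with DBU in MeCN should open the syringyl phenoxide to a quinone methide; conjugate return of the C5 alkoxide should give the 2,3-trans triol F9.
- A Mitsunobu esterification of the primary alcohol of F9 with 21 (PPh3, DIAD, THF, 0 °C), in which the carboxylic acid is by far the most acidic partner, should give 25 directly.

Step 9. The very electron-rich imidate 13 may rearrange to the N-benzyl trichloroacetamide or alkylate an arene faster than it transfers its benzyl group to the hindered alcohol, and the acid may ionise the benzylic lactone. The fallback forms the same ether by reductive etherification of the aldehyde; it sets out from 9 and returns at 14.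
- Me3SiCl and Et3N should convert 9 into the trimethylsilyl ether F10.
- F10, aldehyde 11 and Et3SiH with catalytic Me3SiOTf in CH2Cl2 at −78 °C should give 14 through reduction of the intermediate oxocarbenium ion.

## Further compounds

F1 | step 11 | (4R)-4-[3-methoxy-4-(triisopropylsilyloxy)benzyl]oxolan-2-one | O=C1C[C@@H](Cc2ccc(O[Si](C(C)C)(C(C)C)C(C)C)c(OC)c2)CO1
F2 | step 11 | (3S,4R)-3-{[3,5-dimethoxy-4-(triisopropylsilyloxy)phenyl](hydroxy)methyl}-4-[3-methoxy-4-(triisopropylsilyloxy)benzyl]oxolan-2-one (carbinol epimers) | O=C1OC[C@H](Cc2ccc(O[Si](C(C)C)(C(C)C)C(C)C)c(OC)c2)[C@H]1C(O)c1cc(OC)c(O[Si](C(C)C)(C(C)C)C(C)C)c(OC)c1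
F3 | step 11 | (2R,3R)-2-{[3,5-dimethoxy-4-(triisopropylsilyloxy)phenyl](hydroxy)methyl}-3-[3-methoxy-4-(triisopropylsilyloxy)benzyl]butane-1,4-diol (carbinol epimers) | OC[C@H](Cc1ccc(O[Si](C(C)C)(C(C)C)C(C)C)c(OC)c1)[C@H](CO)C(O)c1cc(OC)c(O[Si](C(C)C)(C(C)C)C(C)C)c(OC)c1
F4 | step 12 | (S)-[(3R,4R,5R)-5-[3,5-dimethoxy-4-(triisopropylsilyloxy)phenyl]-4-(hydroxymethyl)oxolan-3-yl][3-methoxy-4-(triisopropylsilyloxy)phenyl]methanol | OC[C@H]1[C@@H]([C@H](O)c2ccc(O[Si](C(C)C)(C(C)C)C(C)C)c(OC)c2)CO[C@H]1c1cc(OC)c(O[Si](C(C)C)(C(C)C)C(C)C)c(OC)c1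
F5 | step 12 | primary pivalate of F4 | CC(C)(C)C(=O)OC[C@H]1[C@@H]([C@H](O)c2ccc(O[Si](C(C)C)(C(C)C)C(C)C)c(OC)c2)CO[C@H]1c1cc(OC)c(O[Si](C(C)C)(C(C)C)C(C)C)c(OC)c1
F6 | step 12 | O-phenyl thionocarbonate of F5 at the benzylic oxygen | CC(C)(C)C(=O)OC[C@H]1[C@@H]([C@H](OC(=S)Oc2ccccc2)c2ccc(O[Si](C(C)C)(C(C)C)C(C)C)c(OC)c2)CO[C@H]1c1cc(OC)c(O[Si](C(C)C)(C(C)C)C(C)C)c(OC)c1
F7 | step 12 | pivalate of 19 | CC(C)(C)C(=O)OC[C@H]1[C@@H](Cc2ccc(O[Si](C(C)C)(C(C)C)C(C)C)c(OC)c2)CO[C@H]1c1cc(OC)c(O[Si](C(C)C)(C(C)C)C(C)C)c(OC)c1
F8 | step 14 | 4-[(2R,3R,4R)-4-(4-hydroxy-3-methoxybenzyl)-3-(hydroxymethyl)oxolan-2-yl]-2,6-dimethoxyphenol | OC[C@H]1[C@@H](Cc2ccc(O)c(OC)c2)CO[C@H]1c1cc(OC)c(O)c(OC)c1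
F9 | step 14 | 4-[(2S,3R,4R)-4-(4-hydroxy-3-methoxybenzyl)-3-(hydroxymethyl)oxolan-2-yl]-2,6-dimethoxyphenol | OC[C@H]1[C@@H](Cc2ccc(O)c(OC)c2)CO[C@@H]1c1cc(OC)c(O)c(OC)c1
F10 | step 9 | (4R,5S)-5-[3-methoxy-4-(triisopropylsilyloxy)phenyl]-4-[(trimethylsilyloxy)methyl]oxolan-2-one | O=C1O[C@H](c2ccc(O[Si](C(C)C)(C(C)C)C(C)C)c(OC)c2)[C@@H](CO[Si](C)(C)C)C1
A1 | alternative 1 | 4-(tert-butyldimethylsilyloxy)but-2-yn-1-ol | OCC#CCO[Si](C)(C)C(C)(C)C
A2 | alternative 1 | [3-methoxy-4-(triisopropylsilyloxy)benzyl]magnesium chloride | COc1cc(C[Mg]Cl)ccc1O[Si](C(C)C)(C(C)C)C(C)C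
A3 | alternative 1 | (2Z)-4-(tert-butyldimethylsilyloxy)-3-{(S)-[3,5-dimethoxy-4-(triisopropylsilyloxy)phenyl](hydroxy)methyl}-2-[3-methoxy-4-(triisopropylsilyloxy)benzyl]but-2-en-1-ol | OC/C(Cc1ccc(O[Si](C(C)C)(C(C)C)C(C)C)c(OC)c1)=C(/CO[Si](C)(C)C(C)(C)C)[C@@H](O)c1cc(OC)c(O[Si](C(C)C)(C(C)C)C(C)C)c(OC)c1
A4 | alternative 2 | (5S,6S)-5-[(E)-2-(4-benzyloxy-3-methoxyphenyl)ethenyl]-6-[3,5-dimethoxy-4-(tosyloxy)phenyl]-1,3-dioxan-4-one | O=C1OCO[C@H](c2cc(OC)c(OS(=O)(=O)c3ccc(C)cc3)c(OC)c2)[C@@H]1/C=C/c1ccc(OCc2ccccc2)c(OC)c1
A5 | alternative 2 | (3S,3aR,6S,6aS)-3-(4-benzyloxy-3-methoxyphenyl)-6-[3,5-dimethoxy-4-(tosyloxy)phenyl]tetrahydro-1H,3H-furo[3,4-c]furan-1-one | O=C1O[C@H](c3ccc(OCc4ccccc4)c(OC)c3)[C@H]2CO[C@H](c3cc(OC)c(OS(=O)(=O)c4ccc(C)cc4)c(OC)c3)[C@@H]12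
A6 | alternative 3 | 2-[(R)-[3,5-dimethoxy-4-(tert-butyldimethylsilyloxy)phenyl]{[(E)-3-[3-methoxy-4-(tert-butyldimethylsilyloxy)phenyl]prop-2-en-1-yl]oxy}methyl]oxirane (oxirane carbon of either configuration) | C1OC1[C@H](OC/C=C/c1ccc(O[Si](C)(C)C(C)(C)C)c(OC)c1)c1cc(OC)c(O[Si](C)(C)C(C)(C)C)c(OC)c1
A7 | alternative 3 | [(2S,3R,4R)-2-[3,5-dimethoxy-4-(tert-butyldimethylsilyloxy)phenyl]-4-[3-methoxy-4-(tert-butyldimethylsilyloxy)benzyl]oxolan-3-yl]methanol | OC[C@H]1[C@@H](Cc2ccc(O[Si](C)(C)C(C)(C)C)c(OC)c2)CO[C@@H]1c1cc(OC)c(O[Si](C)(C)C(C)(C)C)c(OC)c1
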